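**Retrosynthetic overview**

1. The target is traced back to a flavan that carries a silyloxy group at C4; ionic hydrogenation turns C4 into CH2 and leaves C2 alone.
2. Ring C of that flavan is opened at C4–C4a and at C2–C3, giving a racemic acyclic acetoxy aryl ether (O1–C2 already in place) and a two-carbon enolsilane. Forward, this is a catalytic enantioselective cationic [4+2] (oxa-Povarov) annulation that closes ring C and sets C2.
3. Enabling feature: ring A is a phloroglucinol triether. C4a lies ortho to O1 and to the C5 methoxy group and para to the C7 methoxy group, and it is equivalent to C8 through the local mirror plane through C8a and C6. O1 and the 4-methoxyphenyl ring at C2 stabilise a C2=O1 oxocarbenium ion, so C4a=C8a–O1=C2 is a cationic 2-oxadiene with no regiochemical choice.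
4. The acetoxy ether comes from 3,5-dimethoxy-4-prenylphenol, 4-methoxybenzaldehyde and acetyl bromide; the phenol comes from 3,5-dimethoxyphenol by silylation, lithiation and prenylation between the two methoxy groups, and desilylation.
5. Ring order: rings A and B are bought as arenes; ring C is the only ring formed, in the key step.

Key step: step 5

Remark: the facial sense of the chiral acid in step 5 cannot be predicted with certainty, so the enantiomer to be used is the one that leads to the (2S) series; the acid is a known type of catalyst and its preparation is not counted as a step.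

**Step 1**
Reactants: 1 3,5-dimethoxyphenol
Product: 2 (3,5-dimethoxyphenoxy)tri(propan-2-yl)silane
Conditions: TIPSCl, imidazole, DMF, rt
Reagents that add atoms: chlorotri(propan-2-yl)silane (TIPSCl), CC(C)[Si](Cl)(C(C)C)C(C)C
Why: Silylation of a phenol with a silyl chloride and imidazole is routine, and the bulky triisopropylsilyl ether is a weakly coordinating group that shields both positions next to it in the lithiation that follows.

**Step 2**
Reactants: 2 (3,5-dimethoxyphenoxy)tri(propan-2-yl)silane; 3 1-bromo-3-methylbut-2-ene (prenyl bromide)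
Product: 5 [3,5-dimethoxy-4-(3-methylbut-2-en-1-yl)phenoxy]tri(propan-2-yl)silane, via aryllithium 4 (not isolated)
Conditions: n-BuLi, TMEDA, THF, 0 °C to rt; then 3, −78 °C to rt
Reagents that add atoms: none
Why: Directed ortho-metalation should remove the hydrogen flanked by the two methoxy groups (cooperative direction, the silyloxy group being bulky and a poor director), and the aryllithium should be alkylated at the primary carbon of prenyl bromide in an SN2 reaction.

**Step 3**
Reactants: 5 [3,5-dimethoxy-4-(3-methylbut-2-en-1-yl)phenoxy]tri(propan-2-yl)silane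
Product: 6 3,5-dimethoxy-4-(3-methylbut-2-en-1-yl)phenol
Conditions: TBAF, AcOH, THF, 0 °C
Reagents that add atoms: none
Why: Fluoride-mediated cleavage of an aryl silyl ether is reliable, and the acetic acid buffer keeps the electron-rich phenol from standing as its air-sensitive salt.

**Step 4**
Reactants: 6 3,5-dimethoxy-4-(3-methylbut-2-en-1-yl)phenol; 7 4-methoxybenzaldehyde
Product: 9 [3,5-dimethoxy-4-(3-methylbut-2-en-1-yl)phenoxy](4-methoxyphenyl)methyl acetate (racemic), via bromo(4-methoxyphenyl)methyl acetate 8 (not isolated)
Conditions: 7, AcBr, ZnBr2 (5 mol %), CH2Cl2, 0 °C; then 6, i-Pr2NEt, −20 °C to 0 °C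
Reagents that add atoms: acetyl bromide, CC(=O)Br
Why: Zinc halide-catalysed addition of an acyl bromide to an aldehyde should give the 1-bromoalkyl ester, an SN1-type electrophile that should O-alkylate the phenol under the amine-base conditions used for alkoxymethyl ether formation (Williamson-type etherification), the new acetal stereocentre being formed as a racemate that becomes planar again in step 5.

**Step 5**
Reactants: 9 [3,5-dimethoxy-4-(3-methylbut-2-en-1-yl)phenoxy](4-methoxyphenyl)methyl acetate (racemic); 10 tert-butyldimethyl(vinyloxy)silane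
Product: 13 (2S,4RS)-4-(tert-butyldimethylsilyloxy)-5,7-dimethoxy-2-(4-methoxyphenyl)-6-(3-methylbut-2-en-1-yl)chromane (both C4 epimers), via O-aryl oxocarbenium ion 11 (not isolated), via open-chain silyl oxocarbenium ion 12 (not isolated)
Conditions: 10 (3 equiv), imidodiphosphorimidate acid [Ar2C20H10O2P(=NSO2CF3)]2NH with Ar = 3,5-(CF3)2C6H3 (3 mol %; enantiomer chosen for the (2S)-chromane), toluene, −78 °C; then Et3N
Reagents that add atoms: none
Why: Proposed new method: the acid, silylated in the flask by 10, should abstract the acetate of 9 (the carbonyl oxygen is the most basic site and an acyloxy group cannot support a cation, so the aryloxy group stays) to give the E-configured O-aryl oxocarbenium ion 11 paired with the confined chiral anion; 10 should then attack C2 through its CH2 carbon (C2–C3 bond, Mukaiyama-type addition) and the silyl oxocarbenium carbon C4 of 12 should be attacked by C4a (C4–C4a bond), the whole being a stepwise cationic [4+2] (oxa-Povarov) annulation of the 2-oxadiene C4a=C8a–O1=C2 with the enol ether. The closest known reaction types are the racemic oxa-Povarov reaction of aryloxy oxocarbenium ions with alkenes promoted by SnCl4 and the enantioselective addition of enolsilanes to aldehydes and to oxocarbenium ions from cyclic acetoxy ethers catalysed by confined imidodiphosphorimidate acids; new here are the acyclic O-aryl oxocarbenium ion as the electrophile and the arene closure in the same operation. Ring C is closed by a 6-exo-trig Friedel–Crafts attack of the arene carbon on the oxocarbenium carbon C4. The stereocentre C2 is set under catalyst control, the anion shielding one face of the planar cation 11, which resembles in shape the silyl oxocarbenium ions of aromatic aldehydes that such acids differentiate; C4 is formed without control and is erased in step 6. The step needs enantiofacial selectivity at C2, attack by 10 in preference to the prenyl double bond and to the electron-rich rings (10 is the smallest and strongest π-nucleophile present and is used in excess, which also keeps the acid silylated so that no free strong acid meets the prenyl group), and a single addition (the confined site should exclude the bulky product from further activation); regioselectivity of the closure is not an issue because the two positions ortho to O1 are equivalent and each is activated by O1 and both methoxy groups.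

**Step 6**
Reactants: 13 (2S,4RS)-4-(tert-butyldimethylsilyloxy)-5,7-dimethoxy-2-(4-methoxyphenyl)-6-(3-methylbut-2-en-1-yl)chromane (both C4 epimers)
Product: 14 (2S)-5,7-dimethoxy-2-(4-methoxyphenyl)-6-(3-methylbut-2-en-1-yl)chromane
Conditions: Et3SiH (3 equiv), trimethylsilyl trifluoromethanesulfonate (10 mol %), 2,6-di-tert-butylpyridine (20 mol %), CH2Cl2, −78 °C
Reagents that add atoms: none
Why: Ionic hydrogenation should work because the silyl triflate ionises the C4 silyl ether to a benzylic cation stabilised by O1 and by the methoxy groups at C5 and C7, which should take hydride from Et3SiH well below the temperature at which the C2–O1 bond or the prenyl double bond reacts, so that both C4 epimers converge on the target with C2 untouched.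

**Compound list**

1 | 3,5-dimethoxyphenol | COc1cc(O)cc(OC)c1 | starting material
2 | (3,5-dimethoxyphenoxy)tri(propan-2-yl)silane | COc1cc(O[Si](C(C)C)(C(C)C)C(C)C)cc(OC)c1 | intermediate
3 | 1-bromo-3-methylbut-2-ene (prenyl bromide) | CC(C)=CCBr | starting material
4 | [2,6-dimethoxy-4-(tri(propan-2-yl)silyloxy)phenyl]lithium (not isolated) | COc1cc(O[Si](C(C)C)(C(C)C)C(C)C)cc(OC)c1[Li] | intermediate
5 | [3,5-dimethoxy-4-(3-methylbut-2-en-1-yl)phenoxy]tri(propan-2-yl)silane | COc1cc(O[Si](C(C)C)(C(C)C)C(C)C)cc(OC)c1CC=C(C)C | intermediate
6 | 3,5-dimethoxy-4-(3-methylbut-2-en-1-yl)phenol | COc1cc(O)cc(OC)c1CC=C(C)C | intermediate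
7 | 4-methoxybenzaldehyde | COc1ccc(C=O)cc1 | starting material
8 | bromo(4-methoxyphenyl)methyl acetate (racemic, not isolated) | COc1ccc(C(Br)OC(C)=O)cc1 | intermediate
9 | [3,5-dimethoxy-4-(3-methylbut-2-en-1-yl)phenoxy](4-methoxyphenyl)methyl acetate (racemic) | COc1ccc(C(OC(C)=O)Oc2cc(OC)c(CC=C(C)C)c(OC)c2)cc1 | intermediate
10 | tert-butyldimethyl(vinyloxy)silane | C=CO[Si](C)(C)C(C)(C)C | starting material
11 | (E)-[3,5-dimethoxy-4-(3-methylbut-2-en-1-yl)phenyl](4-methoxybenzylidene)oxonium, cation of the ion pair with the anion of the chiral acid (not isolated) | COc1ccc(/C=[O+]/c2cc(OC)c(CC=C(C)C)c(OC)c2)cc1 | intermediate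
12 | (S)-(tert-butyldimethylsilyl){3-[3,5-dimethoxy-4-(3-methylbut-2-en-1-yl)phenoxy]-3-(4-methoxyphenyl)propylidene}oxonium, cation of the ion pair (not isolated) | COc1ccc([C@@H](Oc2cc(OC)c(CC=C(C)C)c(OC)c2)CC=[O+][Si](C)(C)C(C)(C)C)cc1 | intermediate
13 | (2S,4RS)-4-(tert-butyldimethylsilyloxy)-5,7-dimethoxy-2-(4-methoxyphenyl)-6-(3-methylbut-2-en-1-yl)chromane (both C4 epimers) | COc1ccc([C@@H]2CC(O[Si](C)(C)C(C)(C)C)c3c(cc(OC)c(CC=C(C)C)c3OC)O2)cc1 | intermediate
14 | (2S)-5,7-dimethoxy-2-(4-methoxyphenyl)-6-(3-methylbut-2-en-1-yl)chromane | COc1ccc([C@@H]2CCc3c(cc(OC)c(CC=C(C)C)c3OC)O2)cc1 | target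

**Step count**

Total step count: 6. Longest linear sequence: 6 steps (1 → 2 → 5 → 6 → 9 → 13 → 14).

**Steps most likely to fail**

Step 5 (key step, proposed new method). The acyclic oxocarbenium ion pair may be attacked with poor facial discrimination. The cation may also be intercepted by an electron-rich ring instead of the enolsilane, or the sequence may stall at the open-chain stage and lose the phenol by β-elimination.
Fallback with known chemistry, setting out from 6 and coming back to the route at 14:
- Magnesium-mediated ortho-formylation of 6 (MgCl2, Et3N, paraformaldehyde, MeCN, reflux) should give 6-hydroxy-2,4-dimethoxy-3-(3-methylbut-2-en-1-yl)benzaldehyde F1.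
- Claisen–Schmidt condensation with 4'-methoxyacetophenone (KOH, EtOH) should give (E)-3-[6-hydroxy-2,4-dimethoxy-3-(3-methylbut-2-en-1-yl)phenyl]-1-(4-methoxyphenyl)prop-2-en-1-one F2.
- Hydrogenation of the enone double bond with H2 and RhCl(PPh3)3 in benzene, which should spare the trisubstituted prenyl alkene, should give 3-[6-hydroxy-2,4-dimethoxy-3-(3-methylbut-2-en-1-yl)phenyl]-1-(4-methoxyphenyl)propan-1-one F3.
- Corey–Bakshi–Shibata reduction with the (S)-B-methyl oxazaborolidine from (S)-diphenylprolinol (C18H20BNO) and BH3·SMe2 should give 2-[(3R)-3-hydroxy-3-(4-methoxyphenyl)propyl]-3,5-dimethoxy-4-(3-methylbut-2-en-1-yl)phenol F4.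
- Mitsunobu cyclisation (PPh3, DIAD, THF, 0 °C) should close the O1–C2 bond with inversion and give 14.

Step 4. The bromo ester may revert to aldehyde and acyl bromide or ionise. The phenol would then be O-acetylated, or ring A C-alkylated, instead of being O-alkylated; the acyl acetal may also be lost by hydrolysis during purification.
Fallback, setting out from 6 and coming back at 9:
- Alkylation of 6 with methyl 2-bromo-2-(4-methoxyphenyl)acetate (K2CO3, acetone) should give methyl 2-[3,5-dimethoxy-4-(3-methylbut-2-en-1-yl)phenoxy]-2-(4-methoxyphenyl)acetate F5.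
- Saponification (LiOH, THF/H2O) should give 2-[3,5-dimethoxy-4-(3-methylbut-2-en-1-yl)phenoxy]-2-(4-methoxyphenyl)acetic acid F6.
- Oxidative decarboxylation with Pb(OAc)4 (pyridine, benzene, rt), a known way from 2-aryloxy acids to acetoxy acetals, should give 9.

Step 6. The C2–O1 benzylic ether may ionise, with loss of configurational integrity or reductive ring opening. The C4 cation may also lose a proton and disproportionate through a 2H-chromene instead of capturing hydride.
Fallback that avoids cations at the reduction stage, setting out from 13 and coming back at 14: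
- Desilylation (TBAF, AcOH, THF) should give (2S,4RS)-5,7-dimethoxy-2-(4-methoxyphenyl)-6-(3-methylbut-2-en-1-yl)chroman-4-ol F7.
- Dehydration with methyl N-(triethylammoniosulfonyl)carbamate (benzene, 50 °C, light excluded) should give (2S)-5,7-dimethoxy-2-(4-methoxyphenyl)-6-(3-methylbut-2-en-1-yl)-2H-chromene F8.
- Diimide, generated from 2-nitrobenzenesulfonohydrazide and Et3N in CH2Cl2 at rt, should reduce the cis-disubstituted C3=C4 bond much faster than the trisubstituted prenyl alkene and give 14.

**Further compounds**

F1 | step 5 | 6-hydroxy-2,4-dimethoxy-3-(3-methylbut-2-en-1-yl)benzaldehyde | COc1cc(O)c(C=O)c(OC)c1CC=C(C)C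
F2 | step 5 | (E)-3-[6-hydroxy-2,4-dimethoxy-3-(3-methylbut-2-en-1-yl)phenyl]-1-(4-methoxyphenyl)prop-2-en-1-one | COc1ccc(C(=O)/C=C/c2c(O)cc(OC)c(CC=C(C)C)c2OC)cc1
F3 | step 5 | 3-[6-hydroxy-2,4-dimethoxy-3-(3-methylbut-2-en-1-yl)phenyl]-1-(4-methoxyphenyl)propan-1-one | COc1ccc(C(=O)CCc2c(O)cc(OC)c(CC=C(C)C)c2OC)cc1
F4 | step 5 | 2-[(3R)-3-hydroxy-3-(4-methoxyphenyl)propyl]-3,5-dimethoxy-4-(3-methylbut-2-en-1-yl)phenol | COc1ccc([C@H](O)CCc2c(O)cc(OC)c(CC=C(C)C)c2OC)cc1
F5 | step 4 | methyl 2-[3,5-dimethoxy-4-(3-methylbut-2-en-1-yl)phenoxy]-2-(4-methoxyphenyl)acetate (racemic) | COC(=O)C(Oc1cc(OC)c(CC=C(C)C)c(OC)c1)c1ccc(OC)cc1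
F6 | step 4 | 2-[3,5-dimethoxy-4-(3-methylbut-2-en-1-yl)phenoxy]-2-(4-methoxyphenyl)acetic acid (racemic) | OC(=O)C(Oc1cc(OC)c(CC=C(C)C)c(OC)c1)c1ccc(OC)cc1
F7 | step 6 | (2S,4RS)-5,7-dimethoxy-2-(4-methoxyphenyl)-6-(3-methylbut-2-en-1-yl)chroman-4-ol | COc1ccc([C@@H]2CC(O)c3c(cc(OC)c(CC=C(C)C)c3OC)O2)cc1
F8 | step 6 | (2S)-5,7-dimethoxy-2-(4-methoxyphenyl)-6-(3-methylbut-2-en-1-yl)-2H-chromene | COc1ccc([C@@H]2C=Cc3c(cc(OC)c(CC=C(C)C)c3OC)O2)cc1
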